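**One quantity.** You have 6 questions, and the balance of substrate units shrinks them to one reckoning per flask. Target plus side product is what has been spent of the charge, so if a fraction s of the substrate stands unspent at the end and target holds a fraction P, the share asked is P/(1 − s).

| flask | substrate | coupling partner | remark | time |
|---|---|---|---|---|
| larch | 10 mM | 9.5 mM | run made earlier |  |
| oak | 20 mM | 9.5 mM | run made earlier |  |
| Saturday's | 10 mM (fed, over 12 h) | 9.50 mM | all else is in the flask from the start; the feed brings no volume worth counting | 15 h |
| Monday's | 10 mM (in portions, 3, over 12 h) | 9.50 mM | first portion at the start, last at 12 h | 15 h |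
| Wednesday's | 10 mM (fed, over 3.0 h) | 9.50 mM | all else is in the flask from the start; the feed brings no volume worth counting | 15 h |
| Tuesday's | 10 mM | 9.50 mM (fed, over 12 h) | all else is in the flask from the start; the feed brings no volume worth counting | 15 h |
| Friday's | 10 mM | 9.50 mM | everything together at the start | 15 h |

| run | time / h | target / % | side product / % |
|---|---|---|---|
| larch | 1.33 | 32.5 | 8.6 |
| larch | 3.00 | 44.5 | 20.3 |
| larch | 6.00 | 48.0 | 33.0 |
| larch | 15.0 | 46.8 | 50.1 |
| oak | 0.417 | 13.9 | 3.0 |
| oak | 1.00 | 22.6 | 10.5 |
| oak | 2.00 | 24.5 | 22.0 |
| oak | 3.00 | 20.5 | 30.1 |

(scatter of a reading: 1 percentage point)

- the flask that comes out highest in share of target in target plus side product, or "all alike" when all lie within 1.5 percentage points (Saturday's / Monday's / Wednesday's / Tuesday's / Friday's / all alike)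
- share of target in target plus side product at the end, Saturday's
- share of target in target plus side product at the end, Monday's
- share of target in target plus side product at the end, Wednesday's
- share of target in target plus side product at the end, Tuesday's
- share of target in target plus side product at the end, Friday's

- percent here means substrate units held: one side product counts as two

**Zero point.** The larch run has Friday's recipe, and its last two target readings give the plateau target P = 47.4%. Oak, with twice the substrate, peaks among its readings at 4.90 mM of target against 4.80 mM in larch, so I carry P over to flasks that dose substrate. Tuesday's doses coupling partner instead and stays outside this reckoning. At s = 0 the share is P itself, and in this reckoning a substrate-dosed flask stands above P by the unspent substrate it holds.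

**First estimate.** I expect Monday's to hold the highest s, since its last portion, 33.3% of the charge, enters with 3.00 h to run. Larch substrate, as read from the balance of the readings, falls from 19.0% at 6.00 h to 3.10% at 15.0 h, a pseudo-first-order constant, read there, of λ = 0.201 /h. Applied across Monday's portions, 6.00 h apart, it leaves s = 25.3%.

**Weak link.** But λ is a late reading: in its first 6.00 h larch kept 19.0%, less than the 29.9% that λ allows. So I use that reading as the factor for each gap and keep λ for the last stretch, which gives s = 22.3% and a share of 61.0% for Monday's.

**The forecast.** It names Monday's at 57% (54% to 60%), below my figure, with Saturday's 54.5%, Wednesday's 49.5%, Tuesday's 42.5% and Friday's 48.7%, holding that “Slow feeds therefore look better” for the unreacted substrate that remains.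

**The flask.** Monday's comes out highest at 58.9%, holding at 15.0 h 20% substrate, 47.3% target and 33.0% side product, while Wednesday's stands at 49.3%, Friday's at 48.6% and Tuesday's at 44.0%.

    substrate + coupling partner → target, rate k1*[substrate]*[coupling partner]^1.5 (k = 630 /M^1.5/h)
    substrate + target → side product (k = 20.0 /M/h)

**P again.** With that substrate left, P gives 59.2% for Monday's. For Saturday's, with 15% left, P gives 55.8%, and that flask stands at 55.9%.

The numbers in the tables are calculated on assumed constants, noise included.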